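Readings and results are calculated on assumed constants; noise was put on by code.

The chemist at this flask has one earlier run to go on, the winter run, made with 3.6 mol% of catalyst against 1.8 mol% here, and no run shows what the catalyst charge does.

- winter: starting material 1.1 M; catalyst 3.6 mol%; run made earlier
- flask: starting material 1.1 M; catalyst 1.8 mol%; time 15 d

winter run (percent of the starting material charged)

| time / h | target / % | starting material / % |
|---|---|---|
| 2.00 | 1 | 95 |
| 6.00 | 4 | 95 |
| 10.0 | 6 | 89 |
| 15.0 | 11 | 84 |
| 20.0 | 10 | 77 |
| 30.0 | 13 | 71 |
| 40.0 | 12 | 61 |

(scatter of a reading: 1.5 percentage points)

1. the moment within 15 d at which there is most target
2. the amount of target, in percent of the starting material charged, at that time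

- the numbers in the tables scatter with a standard deviation of 1.5 percentage points
- no earlier run changes the charge of catalyst; that part of a forecast is a guess

Turn the question round: for this flask to have no peak, target would still have to be rising at 15 d. In the winter run target read 13% at 30.0 h and 12% at 40.0 h, level within the scatter, so these readings don't show where the rise ends; 61% of the starting material was left at the last of them. What we can ask is how far the flask runs beyond those readings: to stay within them, it would have to hold that much starting material at the end. We measure the distance by the half-life of the starting material, the time in which it falls to half by all its exits together, taking the decay as pseudo-first-order: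

half-life in the winter run = 2.34 d

half-life needed to stay within the winter readings = 21.0 d

Even at 4.67 d, twice the winter value, the half-life stays 4.50 times short of that, and the flask would end with 10.8% starting material, below the last winter reading. We judge a rise lasting that far unlikely and commit to a peak inside the time, between 1.2 d and 3.33 d, with target at or above the 13% read in the winter run.

The forecast gave 12% (7.5% to 15%) at 2.6 d (1.5 d to 4.5 d), adding: “This catalyst dependence is a guess.”

The flask gives 16.7% at 3.18 d, inside that range, and higher than the winter reading.

    isomer of the product A ⇌ isomer of the product B (K = 12.0, k = 1.10 × 10⁻⁵ s⁻¹)
    starting material ⇌ target (K = 22.0, k = 2.90 × 10⁻⁶ s⁻¹)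
    target ⇌ isomer of the product A (K = 0.780, k = 7.20 × 10⁻⁵ s⁻¹)
    starting material → uncatalysed product (k = 5.50 × 10⁻⁷ s⁻¹)

The winter half-life carries over without any doubling: from 2.34 d the flask should hold 39.0% starting material at 3.18 d, and it holds 39.1%. The height in the flask is held down by the conversion of target into isomer of the product A, the largest single effect: without that step the same run reaches 79.0% of target against 16.7%. A second flask of the same charge, read at 6.0 d, should hold 16.9% starting material, and it holds 17.2%.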